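The route hinges on cutting both bonds to C2 of the 2,3-dihydrobenzofuran, O1–C2 and C2–C3. Because O1 and C3 are carried by neighbouring carbons of ring C (C7a and C3a) and only the aryl-bearing C2 lies between them, ring C can serve as a four-atom o-quinone methide and C2 as a one-carbon sulfonium ylide. One operation should then form two bonds, close the furan ring and set the trans C2/C3 pair, with the absolute sense dictated by a chiral sulfide. The precursors are an o-(1-sulfonylalkyl)phenol from eugenol and a benzylic sulfonium salt of isothiocineole. Lactone and diol unit follow by Claisen, aldol and enolate alkylation chemistry.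

Key step: step 5

Remark 1: the (1R,4R,5R) antipode of the sulfide is assumed to steer the ylide to the 2S product, by analogy with its use in ylide epoxidation; if the sense is the reverse, the (1S,4S,5S) sulfide is used with no other change.
Remark 2: the magnesium-catalysed anti-aldol is assumed to follow the chelated-enolate face preference of oxazolidinone alkylations, so that the (S)-auxiliary gives the (2R,3S) adduct.
Abbreviation: DHB = (2S,3R)-2-(4-benzyloxy-3-methoxyphenyl)-3-[(tert-butyldimethylsilyloxy)methyl]-7-methoxy-2,3-dihydrobenzofuran-5-yl (rings C and D with their protecting groups); TBS = tert-butyldimethylsilyl.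

**Route**

Step 1
Reactants: 1 eugenol; 2 (tert-butyldimethylsilyloxy)acetaldehyde
Product: 4 rac-1-(5-allyl-2-hydroxy-3-methoxyphenyl)-2-(tert-butyldimethylsilyloxy)ethan-1-ol, via bromomagnesium phenoxide 3 (not isolated)
Conditions: EtMgBr (1.0 equiv), Et2O, 0 °C; solvent exchanged for toluene; 2, rt
Reagents that add atoms: none
Why: ortho-specific hydroxyalkylation of a magnesium phenoxide, in which the aldehyde bound to magnesium is delivered to the only free ortho carbon (para is blocked by the allyl group); the carbinol is racemic and is destroyed in step 5.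

Step 2
Reactants: 4 rac-1-(5-allyl-2-hydroxy-3-methoxyphenyl)-2-(tert-butyldimethylsilyloxy)ethan-1-ol
Product: 5 rac-4-allyl-2-methoxy-6-[2-(tert-butyldimethylsilyloxy)-1-(p-tolylsulfonyl)ethyl]phenol
Conditions: p-TolSO2H (1.5 equiv), MgSO4, CH2Cl2, rt
Reagents that add atoms: p-toluenesulfinic acid, Cc1ccc(cc1)S(=O)O
Why: acid-promoted SN1-type substitution of an o-hydroxybenzylic alcohol, the ionised benzylic position being captured at sulfur by sulfinate, under anhydrous weakly acidic conditions that a primary TBS ether should survive.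

Step 3
Reactants: 6 4-benzyloxy-3-methoxybenzyl alcohol
Product: 7 4-benzyloxy-3-methoxybenzyl bromide
Conditions: PBr3 (0.4 equiv), Et2O, 0 °C
Reagents that add atoms: phosphorus tribromide, BrP(Br)Br
Why: standard bromination of an activated benzylic alcohol through its phosphite ester.

Step 4
Reactants: 7 4-benzyloxy-3-methoxybenzyl bromide; 8 (1R,4R,5R)-isothiocineole
Product: 9 (1R,4R,5R)-6-(4-benzyloxy-3-methoxybenzyl)-4,7,7-trimethyl-6-thiabicyclo[3.2.1]octan-6-ium tetrafluoroborate
Conditions: NaBF4 (5 equiv), CH2Cl2/H2O (1:1), rt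
Reagents that add atoms: sodium tetrafluoroborate, [Na+].F[B-](F)(F)F
Why: S-alkylation of a sulfide by a reactive benzylic bromide, driven by exchange of bromide for the non-nucleophilic tetrafluoroborate; alkylation on the less hindered sulfur lone pair should give one sulfonium epimer.

Step 5
Reactants: 5 rac-4-allyl-2-methoxy-6-[2-(tert-butyldimethylsilyloxy)-1-(p-tolylsulfonyl)ethyl]phenol; 9 isothiocineole-derived benzylic sulfonium tetrafluoroborate
Product: 13 (2S,3R)-5-allyl-2-(4-benzyloxy-3-methoxyphenyl)-3-[(tert-butyldimethylsilyloxy)methyl]-7-methoxy-2,3-dihydrobenzofuran, via o-quinone methide 10 (not isolated), via sulfonium ylide 11 (not isolated), via phenoxide–sulfonium betaine 12 (not isolated)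
Conditions: 9 (1.2 equiv), Cs2CO3 (3 equiv), CH2Cl2, −20 °C to rt
Reagents that add atoms: none
Why: Cs2CO3 converts phenol 5 into its phenoxide, which expels p-toluenesulfinate to give o-quinone methide 10, and deprotonates salt 9 at the benzylic carbon to ylide 11; the ylide carbon adds to the exocyclic methide carbon in a conjugate sense, which forms C2–C3, restores the aromaticity of ring C and leaves betaine 12, and the phenoxide then displaces the sulfide to form O1–C2. The closest known reaction type is the formal (4+1) annulation of in situ o-quinone methides with sulfonium ylides, here extended from carbonyl-stabilised ylides to a benzylic ylide whose conjugate additions are familiar from ylide cyclopropanation. The furan ring closes by 5-exo-tet SN2 substitution with inversion at the sulfonium-bearing carbon. C2 is controlled by the bicyclic sulfide, which holds the ylide in one conformation and blocks one of its faces, while C3 is set relative to C2 by the anti placement of the aryl and CH2OTBS groups in the addition and closure transition states, which gives the trans ring. The step needs capture of the methide at carbon before it tautomerises or recombines with sulfinate, trans selectivity and a single enantiomer; the high nucleophilicity of the ylide, the irreversible loss of the sulfide and the stereochemically defined sulfonium centre should secure these, and a sulfide without acidic S–CH groups shuts off methylide formation and Sommelet–Hauser rearrangement.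

Step 6
Reactants: 13 (2S,3R)-5-allyl-2-(4-benzyloxy-3-methoxyphenyl)-3-[(tert-butyldimethylsilyloxy)methyl]-7-methoxy-2,3-dihydrobenzofuran; 14 (R)-but-3-en-2-ol
Product: 15 (2R,3E)-5-(DHB)pent-3-en-2-ol
Conditions: 14 (4 equiv), second-generation Grubbs catalyst (5 mol%), 1,4-benzoquinone (10 mol%), CH2Cl2, 40 °C
Reagents that add atoms: none
Why: olefin cross-metathesis of an allylarene with a secondary allylic alcohol, E-selective under thermodynamic control, with benzoquinone suppressing ruthenium hydride double-bond migration; the carbinol centre of 14 is carried over untouched.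

Step 7
Reactants: 15 (2R,3E)-5-(DHB)pent-3-en-2-ol; 16 triethyl orthoacetate
Product: 18 ethyl (3R,4E)-3-(DHB-methyl)hex-4-enoate, via mixed ketene acetal 17 (not isolated)
Conditions: 16 (10 equiv), EtCO2H (10 mol%), toluene, 130 °C, EtOH distilled off
Reagents that add atoms: none
Why: Johnson–Claisen rearrangement through a chair transition state with the carbinol methyl group equatorial, which transfers the (R) carbinol configuration across the E alkene to the new (3R) centre and leaves an E propenyl group.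

Step 8
Reactants: 18 ethyl (3R,4E)-3-(DHB-methyl)hex-4-enoate
Product: 21 (4R)-4-(DHB-methyl)dihydrofuran-2(3H)-one, via aldehyde 19 (not isolated), via hydroxy ester 20 (not isolated)
Conditions: O3, CH2Cl2/MeOH, NaHCO3, Sudan Red 7B indicator, −78 °C; NaBH4, −78 °C to rt; then PPTS (cat.), CH2Cl2, rt
Reagents that add atoms: ozone, [O-][O+]=O
Why: ozonolysis with reductive work-up followed by lactonisation of the γ-hydroxy ester; the disubstituted alkene reacts far faster than the alkoxyarenes when ozone is dosed to the indicator end point, and the stereocentre is not touched.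

Step 9
Reactants: 22 methyl 3-bromo-4-hydroxy-5-methoxybenzoate
Product: 23 methyl 4-(benzyloxy)-3-bromo-5-methoxybenzoate
Conditions: BnBr, K2CO3, DMF, 50 °C
Reagents that add atoms: benzyl bromide, BrCc1ccccc1
Why: Williamson etherification of an acidic phenol.

Step 10
Reactants: 23 methyl 4-(benzyloxy)-3-bromo-5-methoxybenzoate; 24 (2-tert-butoxy-2-oxoethyl)zinc bromide
Product: 25 methyl 4-(benzyloxy)-3-(2-tert-butoxy-2-oxoethyl)-5-methoxybenzoate
Conditions: 24 (1.3 equiv), Pd(dba)2 (2 mol%), 1,2,3,4,5-pentaphenyl-1'-(di-tert-butylphosphino)ferrocene (2 mol%), THF, rt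
Reagents that add atoms: none
Why: palladium-catalysed Negishi-type coupling of an aryl bromide with a Reformatsky reagent, whose near-neutral conditions tolerate the methyl ester and the benzyl ether.

Step 11
Reactants: 25 methyl 4-(benzyloxy)-3-(2-tert-butoxy-2-oxoethyl)-5-methoxybenzoate
Product: 26 2-[2-(benzyloxy)-3-methoxy-5-(methoxycarbonyl)phenyl]acetic acid
Conditions: CF3CO2H/CH2Cl2 (1:4), 0 °C to rt
Reagents that add atoms: none
Why: acidolysis of a tert-butyl ester by loss of the tert-butyl cation, which leaves the methyl ester and the aryl benzyl ether intact.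

Step 12
Reactants: 26 2-[2-(benzyloxy)-3-methoxy-5-(methoxycarbonyl)phenyl]acetic acid; 27 (S)-4-benzyloxazolidin-2-one
Product: 29 methyl 4-(benzyloxy)-3-{2-[(4S)-4-benzyl-2-oxooxazolidin-3-yl]-2-oxoethyl}-5-methoxybenzoate, via mixed pivalic anhydride 28 (not isolated)
Conditions: t-BuCOCl, Et3N, THF, −20 °C; then 27, LiCl, rt
Reagents that add atoms: none
Why: N-acylation of the oxazolidinone by a mixed anhydride under LiCl/Et3N activation, which avoids strong base on the acidic arylacetyl unit.

Step 13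
Reactants: 29 methyl 4-(benzyloxy)-3-{2-[(4S)-4-benzyl-2-oxooxazolidin-3-yl]-2-oxoethyl}-5-methoxybenzoate; 30 4-benzyloxy-3-methoxybenzaldehyde
Product: 32 (4S)-4-benzyl-3-[(2R,3S)-2-[2-(benzyloxy)-3-methoxy-5-(methoxycarbonyl)phenyl]-3-(4-benzyloxy-3-methoxyphenyl)-3-hydroxypropanoyl]oxazolidin-2-one, via trimethylsilyl ether 31 (not isolated)
Conditions: 30 (1.2 equiv), MgCl2 (20 mol%), Et3N (2 equiv), Me3SiCl (1.5 equiv), EtOAc, rt; then 1 M aq. HCl/THF, 0 °C
Reagents that add atoms: none
Why: magnesium-catalysed direct anti-aldol addition of an N-acyloxazolidinone to a non-enolisable aromatic aldehyde, in which the chelated Z enolate is attacked on the face away from the auxiliary benzyl group (setting 2R) with anti topicity (setting 3S) and silylation of the aldolate drives turnover and blocks retro-aldol.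

Step 14
Reactants: 32 anti-aldol adduct
Product: 33 (1S,2S)-1-(4-benzyloxy-3-methoxyphenyl)-2-[2-(benzyloxy)-5-(hydroxymethyl)-3-methoxyphenyl]propane-1,3-diol
Conditions: LiBH4 (4 equiv), MeOH (4 equiv), THF, 0 to 40 °C
Reagents that add atoms: none
Why: borohydride reduction that cleaves the imide to the primary alcohol with release of the auxiliary and also reduces the aryl methyl ester, without touching either stereocentre.

Step 15
Reactants: 33 (1S,2S)-triol
Product: 34 {4-(benzyloxy)-3-[(4S,5S)-4-(4-benzyloxy-3-methoxyphenyl)-2,2-dimethyl-1,3-dioxan-5-yl]-5-methoxyphenyl}methanol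
Conditions: Me2C(OMe)2, PPTS (cat.), acetone, rt; aq. NaHCO3
Reagents that add atoms: 2,2-dimethoxypropane, COC(C)(C)OC
Why: thermodynamic acetonide formation on the 1,3-diol, which gives a chair dioxane with both aryl groups equatorial and leaves the isolated benzylic alcohol free after work-up.

Step 16
Reactants: 34 acetonide benzylic alcohol
Product: 35 (4S,5S)-5-[2-(benzyloxy)-5-(bromomethyl)-3-methoxyphenyl]-4-(4-benzyloxy-3-methoxyphenyl)-2,2-dimethyl-1,3-dioxane
Conditions: CBr4, PPh3, 2,6-lutidine, CH2Cl2, 0 °C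
Reagents that add atoms: carbon tetrabromide, BrC(Br)(Br)Br
Why: Appel bromination of a primary benzylic alcohol under buffered conditions that spare the acetonide.

Step 17
Reactants: 21 (4R)-4-(DHB-methyl)dihydrofuran-2(3H)-one; 35 ring B benzylic bromide
Product: 37 (3R,4R)-3-{4-(benzyloxy)-3-[(4S,5S)-4-(4-benzyloxy-3-methoxyphenyl)-2,2-dimethyl-1,3-dioxan-5-yl]-5-methoxybenzyl}-4-(DHB-methyl)dihydrofuran-2(3H)-one, via lithium enolate 36 (not isolated)
Conditions: LiN(SiMe3)2 (1.05 equiv), THF, −78 °C; then 35, DMPU, −78 to −30 °C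
Reagents that add atoms: none
Why: alkylation of a γ-butyrolactone enolate, in which the benzylic bromide approaches anti to the C4 substituent and so sets the (3R) centre trans to it, as in dibenzylbutyrolactone lignan syntheses.

Step 18
Reactants: 37 fully protected lactone
Product: 38 tri-O-benzyl ether of the target (phenols of rings A, B and D benzylated, all three alcohols free)
Conditions: AcOH/THF/H2O (3:1:1), 40 °C
Reagents that add atoms: none
Why: mild acidic hydrolysis of the acetonide and the primary TBS ether while the phenols are still benzylated, which keeps the benzylic carbinol from ionising.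

Step 19
Reactants: 38 tri-O-benzyl ether of the target
Product: 39 CNP0186558.2
Conditions: H2 (1 atm), 10% Pd/C, EtOAc/EtOH, rt
Reagents that add atoms: none
Why: hydrogenolysis of three aryl benzyl ethers under neutral conditions, which is faster than cleavage of the benzylic alcohol or of the benzylic C2–O1 bond when hydrogen uptake is monitored.

**Compound list**

1 | eugenol (4-allyl-2-methoxyphenol) | C=CCc1ccc(O)c(OC)c1 | starting material
2 | (tert-butyldimethylsilyloxy)acetaldehyde | CC(C)(C)[Si](C)(C)OCC=O | starting material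
3 | bromomagnesium 4-allyl-2-methoxyphenoxide | C=CCc1ccc(O[Mg]Br)c(OC)c1 | intermediate
4 | rac-1-(5-allyl-2-hydroxy-3-methoxyphenyl)-2-(tert-butyldimethylsilyloxy)ethan-1-ol | C=CCc1cc(OC)c(O)c(C(O)CO[Si](C)(C)C(C)(C)C)c1 | intermediate
5 | rac-4-allyl-2-methoxy-6-[2-(tert-butyldimethylsilyloxy)-1-(p-tolylsulfonyl)ethyl]phenol | C=CCc1cc(OC)c(O)c(C(CO[Si](C)(C)C(C)(C)C)S(=O)(=O)c2ccc(C)cc2)c1 | intermediate
6 | 4-benzyloxy-3-methoxybenzyl alcohol | COc1cc(CO)ccc1OCc1ccccc1 | starting material
7 | 4-benzyloxy-3-methoxybenzyl bromide | COc1cc(CBr)ccc1OCc1ccccc1 | intermediate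
8 | (1R,4R,5R)-4,7,7-trimethyl-6-thiabicyclo[3.2.1]octane (isothiocineole) | C[C@@H]1CC[C@@H]2C[C@H]1SC2(C)C | starting material
9 | (1R,4R,5R)-6-(4-benzyloxy-3-methoxybenzyl)-4,7,7-trimethyl-6-thiabicyclo[3.2.1]octan-6-ium tetrafluoroborate (configuration at sulfur as formed on alkylation, not specified) | C[C@@H]1CC[C@@H]2C[C@H]1[S+](Cc1ccc(OCc3ccccc3)c(OC)c1)C2(C)C.F[B-](F)(F)F | intermediate
10 | (E)-4-allyl-6-[2-(tert-butyldimethylsilyloxy)ethylidene]-2-methoxycyclohexa-2,4-dien-1-one (o-quinone methide) | O=C1C(OC)=CC(CC=C)=C/C1=C\CO[Si](C)(C)C(C)(C)C | intermediate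
11 | benzylic sulfonium ylide derived from 9 | C[C@@H]1CC[C@@H]2C[C@H]1[S+]([CH-]c1ccc(OCc3ccccc3)c(OC)c1)C2(C)C | intermediate
12 | phenoxide–sulfonium betaine (C2–C3 formed, sulfide still attached at the future C2) | C[C@@H]1CC[C@@H]2C[C@H]1[S+]([C@@H](c1ccc(OCc3ccccc3)c(OC)c1)[C@@H](CO[Si](C)(C)C(C)(C)C)c1cc(CC=C)cc(OC)c1[O-])C2(C)C | intermediate
13 | (2S,3R)-5-allyl-2-(4-benzyloxy-3-methoxyphenyl)-3-[(tert-butyldimethylsilyloxy)methyl]-7-methoxy-2,3-dihydrobenzofuran (trans) | C=CCc1cc(OC)c2c(c1)[C@H](CO[Si](C)(C)C(C)(C)C)[C@@H](c1ccc(OCc3ccccc3)c(OC)c1)O2 | intermediate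
14 | (R)-but-3-en-2-ol | C[C@@H](O)C=C | starting material
15 | (2R,3E)-5-(DHB)pent-3-en-2-ol | C[C@@H](O)/C=C/Cc1cc(OC)c2c(c1)[C@H](CO[Si](C)(C)C(C)(C)C)[C@@H](c1ccc(OCc3ccccc3)c(OC)c1)O2 | intermediate
16 | triethyl orthoacetate | CCOC(C)(OCC)OCC | starting material
17 | mixed ketene acetal CH2=C(OEt)–O–CH(CH3)–CH=CH–CH2–DHB | C=C(OCC)O[C@H](C)/C=C/Cc1cc(OC)c2c(c1)[C@H](CO[Si](C)(C)C(C)(C)C)[C@@H](c1ccc(OCc3ccccc3)c(OC)c1)O2 | intermediate
18 | ethyl (3R,4E)-3-(DHB-methyl)hex-4-enoate | CCOC(=O)C[C@H](/C=C/C)Cc1cc(OC)c2c(c1)[C@H](CO[Si](C)(C)C(C)(C)C)[C@@H](c1ccc(OCc3ccccc3)c(OC)c1)O2 | intermediate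
19 | ethyl (3R)-3-formyl-4-(DHB)butanoate | CCOC(=O)C[C@H](C=O)Cc1cc(OC)c2c(c1)[C@H](CO[Si](C)(C)C(C)(C)C)[C@@H](c1ccc(OCc3ccccc3)c(OC)c1)O2 | intermediate
20 | ethyl (3R)-4-hydroxy-3-(DHB-methyl)butanoate | CCOC(=O)C[C@H](CO)Cc1cc(OC)c2c(c1)[C@H](CO[Si](C)(C)C(C)(C)C)[C@@H](c1ccc(OCc3ccccc3)c(OC)c1)O2 | intermediate
21 | (4R)-4-(DHB-methyl)dihydrofuran-2(3H)-one | O=C1C[C@@H](Cc2cc(OC)c3c(c2)[C@H](CO[Si](C)(C)C(C)(C)C)[C@@H](c2ccc(OCc4ccccc4)c(OC)c2)O3)CO1 | intermediate
22 | methyl 3-bromo-4-hydroxy-5-methoxybenzoate | COC(=O)c1cc(Br)c(O)c(OC)c1 | starting material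
23 | methyl 4-(benzyloxy)-3-bromo-5-methoxybenzoate | COC(=O)c1cc(Br)c(OCc2ccccc2)c(OC)c1 | intermediate
24 | (2-tert-butoxy-2-oxoethyl)zinc bromide | CC(C)(C)OC(=O)C[Zn]Br | starting material
25 | methyl 4-(benzyloxy)-3-(2-tert-butoxy-2-oxoethyl)-5-methoxybenzoate | COC(=O)c1cc(CC(=O)OC(C)(C)C)c(OCc2ccccc2)c(OC)c1 | intermediate
26 | 2-[2-(benzyloxy)-3-methoxy-5-(methoxycarbonyl)phenyl]acetic acid | COC(=O)c1cc(CC(=O)O)c(OCc2ccccc2)c(OC)c1 | intermediate
27 | (S)-4-benzyloxazolidin-2-one | O=C1N[C@@H](Cc2ccccc2)CO1 | starting material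
28 | mixed pivalic anhydride of 26 | COC(=O)c1cc(CC(=O)OC(=O)C(C)(C)C)c(OCc2ccccc2)c(OC)c1 | intermediate
29 | methyl 4-(benzyloxy)-3-{2-[(4S)-4-benzyl-2-oxooxazolidin-3-yl]-2-oxoethyl}-5-methoxybenzoate | COC(=O)c1cc(CC(=O)N2C(=O)OC[C@@H]2Cc2ccccc2)c(OCc2ccccc2)c(OC)c1 | intermediate
30 | 4-benzyloxy-3-methoxybenzaldehyde | COc1cc(C=O)ccc1OCc1ccccc1 | starting material
31 | O-trimethylsilyl ether of 32 | O=C1OC[C@H](Cc2ccccc2)N1C(=O)[C@H](c2cc(C(=O)OC)cc(OC)c2OCc2ccccc2)[C@H](O[Si](C)(C)C)c2ccc(OCc3ccccc3)c(OC)c2 | intermediate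
32 | (4S)-4-benzyl-3-[(2R,3S)-2-[2-(benzyloxy)-3-methoxy-5-(methoxycarbonyl)phenyl]-3-(4-benzyloxy-3-methoxyphenyl)-3-hydroxypropanoyl]oxazolidin-2-one | O=C1OC[C@H](Cc2ccccc2)N1C(=O)[C@H](c2cc(C(=O)OC)cc(OC)c2OCc2ccccc2)[C@H](O)c2ccc(OCc3ccccc3)c(OC)c2 | intermediate
33 | (1S,2S)-1-(4-benzyloxy-3-methoxyphenyl)-2-[2-(benzyloxy)-5-(hydroxymethyl)-3-methoxyphenyl]propane-1,3-diol | OC[C@H](c1cc(CO)cc(OC)c1OCc1ccccc1)[C@H](O)c1ccc(OCc2ccccc2)c(OC)c1 | intermediate
34 | {4-(benzyloxy)-3-[(4S,5S)-4-(4-benzyloxy-3-methoxyphenyl)-2,2-dimethyl-1,3-dioxan-5-yl]-5-methoxyphenyl}methanol | CC1(C)OC[C@H](c2cc(CO)cc(OC)c2OCc2ccccc2)[C@@H](c2ccc(OCc3ccccc3)c(OC)c2)O1 | intermediate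
35 | (4S,5S)-5-[2-(benzyloxy)-5-(bromomethyl)-3-methoxyphenyl]-4-(4-benzyloxy-3-methoxyphenyl)-2,2-dimethyl-1,3-dioxane | CC1(C)OC[C@H](c2cc(CBr)cc(OC)c2OCc2ccccc2)[C@@H](c2ccc(OCc3ccccc3)c(OC)c2)O1 | intermediate
36 | lithium enolate of lactone 21 | [Li]OC1=C[C@@H](Cc2cc(OC)c3c(c2)[C@H](CO[Si](C)(C)C(C)(C)C)[C@@H](c2ccc(OCc4ccccc4)c(OC)c2)O3)CO1 | intermediate
37 | (3R,4R)-3-{4-(benzyloxy)-3-[(4S,5S)-4-(4-benzyloxy-3-methoxyphenyl)-2,2-dimethyl-1,3-dioxan-5-yl]-5-methoxybenzyl}-4-(DHB-methyl)dihydrofuran-2(3H)-one | CC1(C)OC[C@H](c2cc(C[C@H]3C(=O)OC[C@@H]3Cc3cc(OC)c4c(c3)[C@H](CO[Si](C)(C)C(C)(C)C)[C@@H](c3ccc(OCc5ccccc5)c(OC)c3)O4)cc(OC)c2OCc2ccccc2)[C@@H](c2ccc(OCc3ccccc3)c(OC)c2)O1 | intermediate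
38 | tri-O-benzyl ether of the target (benzyl on the phenols of rings A, B and D) | COc1cc([C@@H](O)[C@H](CO)c2cc(C[C@H]3C(=O)OC[C@@H]3Cc3cc(OC)c4c(c3)[C@H](CO)[C@@H](c3ccc(OCc5ccccc5)c(OC)c3)O4)cc(OC)c2OCc2ccccc2)ccc1OCc1ccccc1 | intermediate
39 | CNP0186558.2 | COc1cc([C@@H](O)[C@H](CO)c2cc(C[C@H]3C(=O)OC[C@@H]3Cc3cc(OC)c4c(c3)[C@H](CO)[C@@H](c3ccc(O)c(OC)c3)O4)cc(OC)c2O)ccc1O | target

**Step count and risks**

Total step count: 19. Longest linear sequence: 11 steps (22 to 39, steps 9 to 19); the eugenol branch needs 9 steps (1, 2, 5 to 8, 17 to 19).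

Steps most likely to fail:

Step 5. The benzylic ylide adds irreversibly, so any leakage in face selection at the ylide or at the quinone methide is carried straight into the product as the cis isomer or the wrong enantiomer. The alkyl-substituted methide can also be lost to tautomerisation before it is captured. Fallback: the stereochemical burden is taken off the annulation. Bromide 7 is treated with tetrahydrothiophene and NaBF4 to give 1-(4-benzyloxy-3-methoxybenzyl)tetrahydrothiophen-1-ium tetrafluoroborate F1. Sulfone 5 and this salt are annulated with Cs2CO3 in CH2Cl2 to the racemic trans-dihydrobenzofuran F2. The enantiomers are then separated by preparative chromatography on a chiral stationary phase, which brings the route back at 13.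

Step 13. The arylacetyl imide enolises and epimerises more easily than an alkanoyl imide, so anti selectivity and face selectivity may erode during the slow addition to an electron-rich aldehyde. Fallback: acid 26 is activated as anhydride 28 and attached to (S)-4-benzyloxazolidin-2-one to give methyl 4-(benzyloxy)-3-{2-[(4S)-4-benzyl-2-oxooxazolidin-3-yl]-2-oxoethyl}-5-methoxybenzoate F3 (identical to 29). Its dibutylboron Z enolate (Bu2BOTf, i-Pr2NEt, CH2Cl2, −78 °C) is added to aldehyde 30 pre-complexed with Et2AlCl. The open transition state gives the anti adduct, with the α-centre fixed by the face preference of the chelated boron enolate, that is (4S)-4-benzyl-3-[(2R,3S)-2-aryl-3-aryl-3-hydroxypropanoyl]oxazolidin-2-one F4 (identical to 32). Reduction with LiBH4 as in step 14 returns the route at 33.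

Step 6. Migration of the allyl double bond into conjugation with ring C and incomplete E selectivity would both pass through the rearrangement of step 7, each Z molecule ending with the wrong configuration at the lactone β-carbon. Fallback: 13 is cross-metathesised with methyl vinyl ketone (second-generation Grubbs catalyst, CH2Cl2, 40 °C) to the E enone (3E)-5-(DHB)pent-3-en-2-one F5. A Corey–Bakshi–Shibata reduction with (S)-2-methyl-CBS-oxazaborolidine and BH3·SMe2 in THF at −20 °C, with the alkenyl group as the large substituent, then gives the (R) alcohol and returns the route at 15.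

Further compounds
F1 | step 5 | 1-(4-benzyloxy-3-methoxybenzyl)tetrahydrothiophen-1-ium tetrafluoroborate | COc1cc(C[S+]2CCCC2)ccc1OCc1ccccc1.F[B-](F)(F)F
F2 | step 5 | racemic trans-5-allyl-2-(4-benzyloxy-3-methoxyphenyl)-3-[(tert-butyldimethylsilyloxy)methyl]-7-methoxy-2,3-dihydrobenzofuran (both enantiomers) | C=CCc1cc(OC)c2c(c1)[C@H](CO[Si](C)(C)C(C)(C)C)[C@@H](c1ccc(OCc3ccccc3)c(OC)c1)O2.C=CCc1cc(OC)c2c(c1)[C@@H](CO[Si](C)(C)C(C)(C)C)[C@H](c1ccc(OCc3ccccc3)c(OC)c1)O2
F3 | step 13 | methyl 4-(benzyloxy)-3-{2-[(4S)-4-benzyl-2-oxooxazolidin-3-yl]-2-oxoethyl}-5-methoxybenzoate (identical to 29) | COC(=O)c1cc(CC(=O)N2C(=O)OC[C@@H]2Cc2ccccc2)c(OCc2ccccc2)c(OC)c1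
F4 | step 13 | (4S)-4-benzyl-3-[(2R,3S)-2-[2-(benzyloxy)-3-methoxy-5-(methoxycarbonyl)phenyl]-3-(4-benzyloxy-3-methoxyphenyl)-3-hydroxypropanoyl]oxazolidin-2-one (identical to 32, here from the boron enolate) | O=C1OC[C@H](Cc2ccccc2)N1C(=O)[C@H](c2cc(C(=O)OC)cc(OC)c2OCc2ccccc2)[C@H](O)c2ccc(OCc3ccccc3)c(OC)c2
F5 | step 6 | (3E)-5-(DHB)pent-3-en-2-one | CC(=O)/C=C/Cc1cc(OC)c2c(c1)[C@H](CO[Si](C)(C)C(C)(C)C)[C@@H](c1ccc(OCc3ccccc3)c(OC)c1)O2
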